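**Strategy**

Locants follow the target SMILES: C1–C3 side chain, C4–C8 piperidine carbons (ring A), C9–C13 cyclopentane (ring C), C14–C16 trimethylene of the azepane (ring B); ring D is the tetronate. Ring A is carried as a 2,6-disubstituted pyridine and ring B is closed last through N–C16: the pyridine nitrogen displaces a C16 mesylate, and the rigid pyridoazepinium ion is hydrogenated in the same flask. This exploits ring A being a cis-2,6-disubstituted N-alkylpiperidine (N, C4, C8), a reduced pyridinium; C4 and C8 arise cis from the face of H-9. The precursor is a pyridylcyclopentane carrying ring D and all other stereocentres, built from a D-ribose-derived cyclopentenone.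

Key step: step 16

Convention: "top" is the face of ring C that carries the pyridyl (later C8) substituent at C9; "bottom" is the opposite face.
Assumption: the D-ribose-derived enone acetonide and methyl (2E)-3-methoxy-2-methylprop-2-enoate are taken as catalogue compounds.

**Route**

Step 1
Reactants: 1 2,6-dibromopyridine; 2 N,N-dimethylpropanamide
Product: 4 1-(6-bromopyridin-2-yl)propan-1-one, via (6-bromopyridin-2-yl)lithium 3 (not isolated)
Conditions: n-BuLi (1.0 equiv), Et2O, −78 °C; then 2, −78 °C to rt; H2O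
Reagents that add atoms: none
Why: Bromine–lithium exchange stops after one bromine because the lithiated ring is deactivated, and acylation by the tertiary amide gives a tetrahedral adduct that releases the ketone only on work-up (organolithium acylation).

Step 2
Reactants: 4 1-(6-bromopyridin-2-yl)propan-1-one
Product: 5 (1R)-1-(6-bromopyridin-2-yl)propan-1-ol
Conditions: RuCl[(R,R)-TsDPEN](p-cymene) (1 mol%), HCO2H/Et3N (5:2), rt
Reagents that add atoms: none
Why: Noyori-type asymmetric transfer hydrogenation of an aryl alkyl ketone, in which the (R,R)-catalyst should give the R carbinol that becomes C3.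

Step 3
Reactants: 5 (1R)-1-(6-bromopyridin-2-yl)propan-1-ol
Product: 6 2-bromo-6-[(1R)-1-(tert-butyldiphenylsilyloxy)propyl]pyridine
Conditions: TBDPSCl, imidazole, DMF, rt
Reagents that add atoms: tert-butyl(chloro)diphenylsilane, CC(C)(C)[Si](Cl)(c1ccccc1)c1ccccc1
Why: Standard silylation; this silyl ether should survive the acidic acetonide cleavage of step 8 and both oxidations, and is removed by fluoride in step 12.

Step 4
Reactants: 7 (3aR,6aR)-2,2-dimethyl-3a,6a-dihydro-4H-cyclopenta[d][1,3]dioxol-4-one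
Product: 8 (3aR,6aR)-5-iodo-2,2-dimethyl-3a,6a-dihydro-4H-cyclopenta[d][1,3]dioxol-4-one
Conditions: I2, pyridine, CH2Cl2, 0 °C to rt
Reagents that add atoms: iodine, II
Why: α-Iodination of a cyclic enone by conjugate addition of pyridine, iodination of the enolate and elimination, which leaves both acetal stereocentres untouched.

Step 5
Reactants: 6 2-bromo-6-[(1R)-1-(tert-butyldiphenylsilyloxy)propyl]pyridine; 8 (3aR,6aR)-5-iodo-2,2-dimethyl-3a,6a-dihydro-4H-cyclopenta[d][1,3]dioxol-4-one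
Product: 10 (3aR,6aR)-5-{6-[(1R)-1-(tert-butyldiphenylsilyloxy)propyl]pyridin-2-yl}-2,2-dimethyl-3a,6a-dihydro-4H-cyclopenta[d][1,3]dioxol-4-one, via pyridylzinc bromide 9 (not isolated)
Conditions: active Zn powder (Zn*), THF, 50 °C; then 8, Pd2(dba)3 (2.5 mol%), P(2-furyl)3 (10 mol%), THF/DMF, rt
Reagents that add atoms: none
Why: Negishi coupling of a 2-pyridylzinc halide with an α-iodoenone should form the C8–C9 bond under neutral conditions that do not disturb the base-sensitive acetonide enone.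

Step 6
Reactants: 10 (3aR,6aR)-5-{6-[(1R)-1-(tert-butyldiphenylsilyloxy)propyl]pyridin-2-yl}-2,2-dimethyl-3a,6a-dihydro-4H-cyclopenta[d][1,3]dioxol-4-one
Product: 11 (3aR,5R,6S,6aR)-5-{6-[(1R)-1-(tert-butyldiphenylsilyloxy)propyl]pyridin-2-yl}-2,2,6-trimethyltetrahydro-4H-cyclopenta[d][1,3]dioxol-4-one
Conditions: MeLi (2 equiv), CuI, Et2O, −78 °C; then 10, −78 to −40 °C; aq. NH4Cl
Reagents that add atoms: lithium dimethylcuprate, [Li+].C[Cu-]C
Why: Cuprate conjugate addition should deliver methyl to C10 on the convex face anti to the acetonide, and the very acidic C9 (α to ketone and pyridine) then equilibrates to pyridyl trans to methyl, i.e. on the top face.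

Step 7
Reactants: 11 (3aR,5R,6S,6aR)-5-{6-[(1R)-1-(tert-butyldiphenylsilyloxy)propyl]pyridin-2-yl}-2,2,6-trimethyltetrahydro-4H-cyclopenta[d][1,3]dioxol-4-one
Product: 12 (3aR,4S,5R,6S,6aR)-5-{6-[(1R)-1-(tert-butyldiphenylsilyloxy)propyl]pyridin-2-yl}-2,2,6-trimethyl-4-(prop-2-en-1-yl)tetrahydro-4H-cyclopenta[d][1,3]dioxol-4-ol
Conditions: allyl bromide, Zn dust, THF/sat. aq. NH4Cl, 0 °C to rt
Reagents that add atoms: allyl bromide, C=CCBr
Why: Aqueous Barbier allylation tolerates the strongly enolisable α-pyridyl ketone, and the allylzinc should attack C13 from the bottom face, anti to both the C9 pyridyl group and the C12 acetonide oxygen, giving C13 with OH top and allyl bottom.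

Step 8
Reactants: 12 (3aR,4S,5R,6S,6aR)-5-{6-[(1R)-1-(tert-butyldiphenylsilyloxy)propyl]pyridin-2-yl}-2,2,6-trimethyl-4-(prop-2-en-1-yl)tetrahydro-4H-cyclopenta[d][1,3]dioxol-4-ol
Product: 13 (1S,2R,3R,4S,5R)-5-{6-[(1R)-1-(tert-butyldiphenylsilyloxy)propyl]pyridin-2-yl}-4-methyl-1-(prop-2-en-1-yl)cyclopentane-1,2,3-triol
Conditions: 2 M aq. HCl, MeOH, 40 °C
Reagents that add atoms: none
Why: Acid hydrolysis of the cis-fused isopropylidene acetal, which the tert-butyldiphenylsilyl ether (next to a protonated pyridine) and the tertiary alcohol should tolerate.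

Step 9
Reactants: 13 (1S,2R,3R,4S,5R)-5-{6-[(1R)-1-(tert-butyldiphenylsilyloxy)propyl]pyridin-2-yl}-4-methyl-1-(prop-2-en-1-yl)cyclopentane-1,2,3-triol
Product: 14 (4R,5S)-4-{6-[(1R)-1-(tert-butyldiphenylsilyloxy)propyl]pyridin-2-yl}-2,5-dihydroxy-3-methyl-5-(prop-2-en-1-yl)cyclopent-2-en-1-one
Conditions: IBX (4 equiv), DMSO, 40 °C
Reagents that add atoms: none
Why: IBX oxidises 1,2-diols to 1,2-diones without C–C cleavage, and the C11/C12 dione can enolise only towards C10 (C13 is quaternary), giving the diosphenol with C12 as the ketone; C10 and C11 are deliberately flattened and reset in steps 12 and 13.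

Step 10
Reactants: 14 (4R,5S)-4-{6-[(1R)-1-(tert-butyldiphenylsilyloxy)propyl]pyridin-2-yl}-2,5-dihydroxy-3-methyl-5-(prop-2-en-1-yl)cyclopent-2-en-1-one
Product: 15 (4R,5S)-2,5-bis(tert-butyldimethylsilyloxy)-4-{6-[(1R)-1-(tert-butyldiphenylsilyloxy)propyl]pyridin-2-yl}-3-methyl-5-(prop-2-en-1-yl)cyclopent-2-en-1-one
Conditions: TBSOTf (2.5 equiv), 2,6-lutidine, CH2Cl2, −78 to 0 °C
Reagents that add atoms: tert-butyldimethylsilyl trifluoromethanesulfonate, CC(C)(C)[Si](C)(C)OS(=O)(=O)C(F)(F)F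
Why: Silyl triflate silylates both the acidic enol and the tertiary C13 alcohol, whose bulky silyl ether later screens the top face of C12 and blocks retro-aldol opening.

Step 11
Reactants: 15 (4R,5S)-2,5-bis(tert-butyldimethylsilyloxy)-4-{6-[(1R)-1-(tert-butyldiphenylsilyloxy)propyl]pyridin-2-yl}-3-methyl-5-(prop-2-en-1-yl)cyclopent-2-en-1-one; 16 methyl (2E)-3-methoxy-2-methylprop-2-enoate
Product: 18 (5S,8R,9S)-6,9-bis(tert-butyldimethylsilyloxy)-8-{6-[(1R)-1-(tert-butyldiphenylsilyloxy)propyl]pyridin-2-yl}-4-methoxy-3,7-dimethyl-9-(prop-2-en-1-yl)-1-oxaspiro[4.4]nona-3,6-dien-2-one, via lithiated acrylate 17 (not isolated)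
Conditions: 16 (2.5 equiv), LDA, THF, −90 °C; then 15, −90 to −20 °C; H2O
Reagents that add atoms: none
Why: The β-methoxyacrylate is lithiated at the β-carbon cis to the ester (chelation), this vinyl anion adds 1,2 to the C12 ketone and the alkoxide lactonises onto the cis ester (β-lithioacrylate tetronate annulation); attack anti to the C13–O bond (polar Felkin–Anh, silyl group over the top face) should set C12 with oxygen top and the ring D carbon bottom.

Step 12
Reactants: 18 (5S,8R,9S)-6,9-bis(tert-butyldimethylsilyloxy)-8-{6-[(1R)-1-(tert-butyldiphenylsilyloxy)propyl]pyridin-2-yl}-4-methoxy-3,7-dimethyl-9-(prop-2-en-1-yl)-1-oxaspiro[4.4]nona-3,6-dien-2-one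
Product: 20 (5R,7S,8R,9S)-9-hydroxy-8-{6-[(1R)-1-hydroxypropyl]pyridin-2-yl}-4-methoxy-3,7-dimethyl-9-(prop-2-en-1-yl)-1-oxaspiro[4.4]non-3-ene-2,6-dione, via silylated C11 ketone 19 (not isolated)
Conditions: TBAF (1.1 equiv), THF, 0 °C; then 48% aq. HF, MeCN, rt
Reagents that add atoms: none
Why: Fluoride cleaves the silyl enol ether to the C11 ketone enolate, whose reprotonation should equilibrate C10 to methyl trans to the C9 pyridyl group while the C13 oxygen is still silylated (no retro-aldol possible), and acidic HF then removes the remaining silyl ethers (desilylation with thermodynamic control at C10).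

Step 13
Reactants: 20 (5R,7S,8R,9S)-9-hydroxy-8-{6-[(1R)-1-hydroxypropyl]pyridin-2-yl}-4-methoxy-3,7-dimethyl-9-(prop-2-en-1-yl)-1-oxaspiro[4.4]non-3-ene-2,6-dione
Product: 21 (5R,6S,7S,8R,9S)-6,9-dihydroxy-8-{6-[(1R)-1-hydroxypropyl]pyridin-2-yl}-4-methoxy-3,7-dimethyl-9-(prop-2-en-1-yl)-1-oxaspiro[4.4]non-3-en-2-one
Conditions: Me4NBH(OAc)3, MeCN/AcOH (1:1), −20 °C
Reagents that add atoms: none
Why: Hydroxyl-directed triacetoxyborohydride reduction of a β-hydroxy ketone, in which hydride is delivered from boron bound to the top-face C13 hydroxyl and should give the 1,3-anti diol, i.e. C11–OH on the bottom face.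

Step 14
Reactants: 21 (5R,6S,7S,8R,9S)-6,9-dihydroxy-8-{6-[(1R)-1-hydroxypropyl]pyridin-2-yl}-4-methoxy-3,7-dimethyl-9-(prop-2-en-1-yl)-1-oxaspiro[4.4]non-3-en-2-one
Product: 22 (5S,6S,7S,8R,9S)-4-methoxy-3,7-dimethyl-9-(prop-2-en-1-yl)-6,9-bis(triethylsilyloxy)-8-{6-[(1R)-1-(triethylsilyloxy)propyl]pyridin-2-yl}-1-oxaspiro[4.4]non-3-en-2-one
Conditions: TESOTf (4 equiv), 2,6-lutidine, CH2Cl2, −40 to 0 °C
Reagents that add atoms: triethylsilyl trifluoromethanesulfonate, CC[Si](CC)(CC)OS(=O)(=O)C(F)(F)F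
Why: Exhaustive silylation leaves no free hydroxyl, so that step 16 can activate only the C16 hydroxyl and the C13 oxygen cannot close a tetrahydrofuran.

Step 15
Reactants: 22 (5S,6S,7S,8R,9S)-4-methoxy-3,7-dimethyl-9-(prop-2-en-1-yl)-6,9-bis(triethylsilyloxy)-8-{6-[(1R)-1-(triethylsilyloxy)propyl]pyridin-2-yl}-1-oxaspiro[4.4]non-3-en-2-one
Product: 24 (5S,6S,7S,8R,9S)-9-(3-hydroxypropyl)-4-methoxy-3,7-dimethyl-6,9-bis(triethylsilyloxy)-8-{6-[(1R)-1-(triethylsilyloxy)propyl]pyridin-2-yl}-1-oxaspiro[4.4]non-3-en-2-one, via B-alkyl-9-BBN adduct 23 (not isolated)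
Conditions: 9-BBN, THF, 0 °C to rt; then 30% H2O2, aq. NaOAc, 0 °C
Reagents that add atoms: hydrogen peroxide, OO
Why: Anti-Markovnikov hydroboration of the terminal alkene with 9-BBN (the tetrasubstituted tetronate alkene and the hindered pyridine should be inert) and mild oxidation place the hydroxyl on C16.

Step 16
Reactants: 24 (5S,6S,7S,8R,9S)-9-(3-hydroxypropyl)-4-methoxy-3,7-dimethyl-6,9-bis(triethylsilyloxy)-8-{6-[(1R)-1-(triethylsilyloxy)propyl]pyridin-2-yl}-1-oxaspiro[4.4]non-3-en-2-one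
Product: 28 CNP0267781.1, via C16 mesylate 25 (not isolated), via silylated pyridoazepinium mesylate 26 (not isolated), via pyridoazepinium triol mesylate 27 (not isolated)
Conditions: Ms2O (1.2 equiv), i-Pr2NEt (1.3 equiv), CH2Cl2, 0 °C; MeCN, 80 °C; 2 M HCl, MeOH/H2O, rt; H2 (4 atm), PtO2, rt; aq. NaHCO3
Reagents that add atoms: none
Why: The sulfonate formed at C16 is displaced by the pyridine nitrogen in an intramolecular Menshutkin SN2 reaction, acid then strips the triethylsilyl ethers, and the pyridinium ring takes up three H2 on the PtO2 surface by all-syn delivery from one face. The closest known reaction type is the cyclisation of 2-(ω-sulfonyloxyalkyl)pyridines to quinolizinium-type salts followed by catalytic hydrogenation to cis-2,6-disubstituted N-alkylpiperidines. Ring B closes by 7-exo-tet N-alkylation; ring A is not closed here but dearomatised. C8 and C4 should both be set by hydrogen adding to the face that carries the pseudo-axial H-9, because the opposite face is screened by C10 and the axial C13 oxygen of the trans-fused ring C; at the other end, 1,3-allylic strain puts H-3 in the ring plane towards C16, which places the small, surface-binding C3 hydroxyl on the same face and the ethyl group on the screened face, so both controls agree. The step needs N- over O-alkylation and reduction of the pyridinium without touching ring D: the first is secured by having every hydroxyl silylated during the alkylation (only C16 carries a leaving group), the second by the tetrasubstituted, vinylogous-carbonate character of the tetronate alkene.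

**Compound list**

1 | 2,6-dibromopyridine | Brc1cccc(Br)n1 | starting material
2 | N,N-dimethylpropanamide | CCC(=O)N(C)C | starting material
3 | (6-bromopyridin-2-yl)lithium | [Li]c1cccc(Br)n1 | intermediate (not isolated)
4 | 1-(6-bromopyridin-2-yl)propan-1-one | CCC(=O)c1cccc(Br)n1 | intermediate
5 | (1R)-1-(6-bromopyridin-2-yl)propan-1-ol | CC[C@@H](O)c1cccc(Br)n1 | intermediate
6 | 2-bromo-6-[(1R)-1-(tert-butyldiphenylsilyloxy)propyl]pyridine | CC[C@@H](O[Si](c5ccccc5)(c6ccccc6)C(C)(C)C)c1cccc(Br)n1 | intermediate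
7 | (3aR,6aR)-2,2-dimethyl-3a,6a-dihydro-4H-cyclopenta[d][1,3]dioxol-4-one | C1=C[C@@H](OC(C)(C)O2)[C@@H]2C1=O | starting material
8 | (3aR,6aR)-5-iodo-2,2-dimethyl-3a,6a-dihydro-4H-cyclopenta[d][1,3]dioxol-4-one | IC1=C[C@@H](OC(C)(C)O2)[C@@H]2C1=O | intermediate
9 | {6-[(1R)-1-(tert-butyldiphenylsilyloxy)propyl]pyridin-2-yl}zinc bromide | CC[C@@H](O[Si](c5ccccc5)(c6ccccc6)C(C)(C)C)c1cccc([Zn]Br)n1 | intermediate (not isolated)
10 | (3aR,6aR)-5-{6-[(1R)-1-(tert-butyldiphenylsilyloxy)propyl]pyridin-2-yl}-2,2-dimethyl-3a,6a-dihydro-4H-cyclopenta[d][1,3]dioxol-4-one | CC[C@@H](O[Si](c5ccccc5)(c6ccccc6)C(C)(C)C)c1cccc(n1)C3=C[C@@H](OC(C)(C)O4)[C@@H]4C3=O | intermediate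
11 | (3aR,5R,6S,6aR)-5-{6-[(1R)-1-(tert-butyldiphenylsilyloxy)propyl]pyridin-2-yl}-2,2,6-trimethyltetrahydro-4H-cyclopenta[d][1,3]dioxol-4-one (pyridyl top, methyl bottom, acetonide top) | CC[C@@H](O[Si](c5ccccc5)(c6ccccc6)C(C)(C)C)c1cccc(n1)[C@H]3[C@H](C)[C@@H](OC(C)(C)O4)[C@@H]4C3=O | intermediate
12 | (3aR,4S,5R,6S,6aR)-5-{6-[(1R)-1-(tert-butyldiphenylsilyloxy)propyl]pyridin-2-yl}-2,2,6-trimethyl-4-(prop-2-en-1-yl)tetrahydro-4H-cyclopenta[d][1,3]dioxol-4-ol (C13–OH top, allyl bottom) | CC[C@@H](O[Si](c5ccccc5)(c6ccccc6)C(C)(C)C)c1cccc(n1)[C@H]3[C@H](C)[C@@H](OC(C)(C)O4)[C@@H]4[C@]3(O)CC=C | intermediate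
13 | (1S,2R,3R,4S,5R)-5-{6-[(1R)-1-(tert-butyldiphenylsilyloxy)propyl]pyridin-2-yl}-4-methyl-1-(prop-2-en-1-yl)cyclopentane-1,2,3-triol | CC[C@@H](O[Si](c5ccccc5)(c6ccccc6)C(C)(C)C)c1cccc(n1)[C@H]3[C@H](C)[C@@H](O)[C@@H](O)[C@]3(O)CC=C | intermediate
14 | (4R,5S)-4-{6-[(1R)-1-(tert-butyldiphenylsilyloxy)propyl]pyridin-2-yl}-2,5-dihydroxy-3-methyl-5-(prop-2-en-1-yl)cyclopent-2-en-1-one | CC[C@@H](O[Si](c5ccccc5)(c6ccccc6)C(C)(C)C)c1cccc(n1)[C@H]3C(C)=C(O)C(=O)[C@]3(O)CC=C | intermediate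
15 | (4R,5S)-2,5-bis(tert-butyldimethylsilyloxy)-4-{6-[(1R)-1-(tert-butyldiphenylsilyloxy)propyl]pyridin-2-yl}-3-methyl-5-(prop-2-en-1-yl)cyclopent-2-en-1-one | CC[C@@H](O[Si](c5ccccc5)(c6ccccc6)C(C)(C)C)c1cccc(n1)[C@H]3C(C)=C(O[Si](C)(C)C(C)(C)C)C(=O)[C@]3(O[Si](C)(C)C(C)(C)C)CC=C | intermediate
16 | methyl (2E)-3-methoxy-2-methylprop-2-enoate | CO/C=C(\C)C(=O)OC | starting material
17 | methyl (2E)-3-lithio-3-methoxy-2-methylprop-2-enoate (lithium cis to the ester) | [Li]/C(OC)=C(/C)C(=O)OC | intermediate (not isolated)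
18 | (5S,8R,9S)-6,9-bis(tert-butyldimethylsilyloxy)-8-{6-[(1R)-1-(tert-butyldiphenylsilyloxy)propyl]pyridin-2-yl}-4-methoxy-3,7-dimethyl-9-(prop-2-en-1-yl)-1-oxaspiro[4.4]nona-3,6-dien-2-one | CC[C@@H](O[Si](c5ccccc5)(c6ccccc6)C(C)(C)C)c1cccc(n1)[C@H]3C(C)=C(O[Si](C)(C)C(C)(C)C)[C@@]4(OC(=O)C(C)=C4OC)[C@]3(O[Si](C)(C)C(C)(C)C)CC=C | intermediate
19 | (5S,7S,8R,9S)-9-(tert-butyldimethylsilyloxy)-8-{6-[(1R)-1-(tert-butyldiphenylsilyloxy)propyl]pyridin-2-yl}-4-methoxy-3,7-dimethyl-9-(prop-2-en-1-yl)-1-oxaspiro[4.4]non-3-ene-2,6-dione | CC[C@@H](O[Si](c5ccccc5)(c6ccccc6)C(C)(C)C)c1cccc(n1)[C@H]3[C@H](C)C(=O)[C@@]4(OC(=O)C(C)=C4OC)[C@]3(O[Si](C)(C)C(C)(C)C)CC=C | intermediate (not isolated)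
20 | (5R,7S,8R,9S)-9-hydroxy-8-{6-[(1R)-1-hydroxypropyl]pyridin-2-yl}-4-methoxy-3,7-dimethyl-9-(prop-2-en-1-yl)-1-oxaspiro[4.4]non-3-ene-2,6-dione | CC[C@@H](O)c1cccc(n1)[C@H]3[C@H](C)C(=O)[C@@]4(OC(=O)C(C)=C4OC)[C@]3(O)CC=C | intermediate
21 | (5R,6S,7S,8R,9S)-6,9-dihydroxy-8-{6-[(1R)-1-hydroxypropyl]pyridin-2-yl}-4-methoxy-3,7-dimethyl-9-(prop-2-en-1-yl)-1-oxaspiro[4.4]non-3-en-2-one | CC[C@@H](O)c1cccc(n1)[C@H]3[C@H](C)[C@H](O)[C@@]4(OC(=O)C(C)=C4OC)[C@]3(O)CC=C | intermediate
22 | (5S,6S,7S,8R,9S)-4-methoxy-3,7-dimethyl-9-(prop-2-en-1-yl)-6,9-bis(triethylsilyloxy)-8-{6-[(1R)-1-(triethylsilyloxy)propyl]pyridin-2-yl}-1-oxaspiro[4.4]non-3-en-2-one | CC[C@@H](O[Si](CC)(CC)CC)c1cccc(n1)[C@H]3[C@H](C)[C@H](O[Si](CC)(CC)CC)[C@@]4(OC(=O)C(C)=C4OC)[C@]3(O[Si](CC)(CC)CC)CC=C | intermediate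
23 | B-alkyl-9-BBN adduct of 22 (9-borabicyclo[3.3.1]nonan-9-yl on C16) | CC[C@@H](O[Si](CC)(CC)CC)c1cccc(n1)[C@H]3[C@H](C)[C@H](O[Si](CC)(CC)CC)[C@@]4(OC(=O)C(C)=C4OC)[C@]3(O[Si](CC)(CC)CC)CCCB5C6CCCC5CCC6 | intermediate (not isolated)
24 | (5S,6S,7S,8R,9S)-9-(3-hydroxypropyl)-4-methoxy-3,7-dimethyl-6,9-bis(triethylsilyloxy)-8-{6-[(1R)-1-(triethylsilyloxy)propyl]pyridin-2-yl}-1-oxaspiro[4.4]non-3-en-2-one | CC[C@@H](O[Si](CC)(CC)CC)c1cccc(n1)[C@H]3[C@H](C)[C@H](O[Si](CC)(CC)CC)[C@@]4(OC(=O)C(C)=C4OC)[C@]3(O[Si](CC)(CC)CC)CCCO | intermediate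
25 | C16 methanesulfonate of 24 | CC[C@@H](O[Si](CC)(CC)CC)c1cccc(n1)[C@H]3[C@H](C)[C@H](O[Si](CC)(CC)CC)[C@@]4(OC(=O)C(C)=C4OC)[C@]3(O[Si](CC)(CC)CC)CCCOS(C)(=O)=O | intermediate (not isolated)
26 | tris(triethylsilyl) pyrido[1,2-a]azepinium methanesulfonate (ring B closed, ring A aromatic) | CC[C@@H](O[Si](CC)(CC)CC)c1cccc2[C@H]3[C@H](C)[C@H](O[Si](CC)(CC)CC)[C@@]4(OC(=O)C(C)=C4OC)[C@]3(O[Si](CC)(CC)CC)CCC[n+]12.CS(=O)(=O)[O-] | intermediate (not isolated)
27 | pyrido[1,2-a]azepinium triol methanesulfonate (C3, C11, C13 hydroxyls free) | CC[C@@H](O)c1cccc2[C@H]3[C@H](C)[C@H](O)[C@@]4(OC(=O)C(C)=C4OC)[C@]3(O)CCC[n+]12.CS(=O)(=O)[O-] | intermediate (not isolated)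
28 | CNP0267781.1 (3R,4R,8S,9R,10S,11S,12R,13S by the locants above) | CC[C@@H](O)[C@H]1CCC[C@H]2[C@H]3[C@H](C)[C@H](O)[C@@]4(OC(=O)C(C)=C4OC)[C@]3(O)CCCN12 | target

**Step count and risks**

Total steps: 16. Longest linear sequence: 15 steps (steps 1–3 and 5–16).

Steps most likely to fail:

1. Step 16. Quaternisation at the nitrogen, which is flanked by two branched substituents, may be slow. Participation of the C13 silyl ether oxygen at C16 (cyclic oxonium, loss of silyl, tetrahydrofuran) or elimination could then compete, residual base could epimerise C9 of the pyridinium, and hydrogen could partly add to the other face. Fallback, from 24 to 28: Dess–Martin oxidation of the primary alcohol should give the C16 aldehyde F1. 2 M HCl in THF removes the three silyl groups, and the freed C13 hydroxyl closes onto the aldehyde to give the spiro lactol F2. Hydrogenation of F2 over PtO2 in AcOH should reduce the protonated pyridine to the cis-2,6-piperidine; the secondary amine then condenses with the lactol and the iminium ion is reduced in the same flask, closing ring B by intramolecular reductive amination to 28.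

2. Step 11. The basic vinyllithium may abstract the proton at C9 (γ to the enone carbonyl and α to the pyridine) instead of adding to C12, or may approach the top face. Fallback, from 15 to 19: the slimmer and less basic lithium acetylide of methyl propiolate (LDA, THF, −78 °C) should add to C12 to give the propargylic alcohol F3. NaOMe in MeOH effects conjugate addition of methoxide, lactonisation and methanolysis of the enol silyl ether, giving the 3-unsubstituted tetronate ketone F4. NBS in MeCN brominates C3 of the tetronate to give bromotetronate F5. Suzuki–Miyaura methylation (trimethylboroxine, PdCl2(dppf), K2CO3, dioxane, 90 °C) returns to 19, which is then taken through the aqueous HF stage of step 12.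

3. Step 13. The hindered tertiary C13 hydroxyl may fail to exchange onto boron, so that the ketone is not reduced or is reduced without direction and with the wrong sense. Fallback, from 19 (isolated after the fluoride stage of step 12) to 21: reagent-controlled Corey–Bakshi–Shibata reduction ((R)-2-methyl-CBS-oxazaborolidine, catecholborane, toluene, −78 °C), in which the quaternary C12 acts as the large group, should give the silyl-protected C11 carbinol F6. 48% aq. HF in MeCN then removes both silyl ethers and returns to 21.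

**Further compounds**

F1 | step 16 | C16 aldehyde: 3-[(5S,6S,7S,8R,9S)-4-methoxy-3,7-dimethyl-2-oxo-6,9-bis(triethylsilyloxy)-8-{6-[(1R)-1-(triethylsilyloxy)propyl]pyridin-2-yl}-1-oxaspiro[4.4]non-3-en-9-yl]propanal | CC[C@@H](O[Si](CC)(CC)CC)c1cccc(n1)[C@H]3[C@H](C)[C@H](O[Si](CC)(CC)CC)[C@@]4(OC(=O)C(C)=C4OC)[C@]3(O[Si](CC)(CC)CC)CCC=O
F2 | step 16 | spiro lactol: desilylated F1 in which the C13 oxygen is bonded to C16 as a 2-hydroxytetrahydrofuran (anomeric mixture) | CC[C@@H](O)c1cccc(n1)[C@H]3[C@H](C)[C@H](O)[C@@]4(OC(=O)C(C)=C4OC)[C@]3(O5)CCC5O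
F3 | step 11 | C12 propargylic alcohol: methyl 3-[C12 carbinol of 15]prop-2-ynoate (OH top, alkynoate bottom) | CC[C@@H](O[Si](c5ccccc5)(c6ccccc6)C(C)(C)C)c1cccc(n1)[C@H]3C(C)=C(O[Si](C)(C)C(C)(C)C)[C@@](C#CC(=O)OC)(O)[C@]3(O[Si](C)(C)C(C)(C)C)CC=C
F4 | step 11 | 3-unsubstituted tetronate ketone (19 lacking the ring D methyl group) | CC[C@@H](O[Si](c5ccccc5)(c6ccccc6)C(C)(C)C)c1cccc(n1)[C@H]3[C@H](C)C(=O)[C@@]4(OC(=O)C=C4OC)[C@]3(O[Si](C)(C)C(C)(C)C)CC=C
F5 | step 11 | 3-bromotetronate ketone (19 with bromine in place of the ring D methyl group) | CC[C@@H](O[Si](c5ccccc5)(c6ccccc6)C(C)(C)C)c1cccc(n1)[C@H]3[C@H](C)C(=O)[C@@]4(OC(=O)C(Br)=C4OC)[C@]3(O[Si](C)(C)C(C)(C)C)CC=C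
F6 | step 13 | silyl-protected C11 carbinol (21 with C13–OTBS and C3–OTBDPS) | CC[C@@H](O[Si](c5ccccc5)(c6ccccc6)C(C)(C)C)c1cccc(n1)[C@H]3[C@H](C)[C@H](O)[C@@]4(OC(=O)C(C)=C4OC)[C@]3(O[Si](C)(C)C(C)(C)C)CC=C
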